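**Plan**
1. Retrosynthetic cuts, in order: C12–C13 (butenolide joined last); the C19 acetate; C8=C17; C4–C18 together with the C5–H bond; then C1–C2 and C4–C5 of ring A in one operation; then C10–C1, C10–C20 and C9–C11, back to p-benzoquinone mono(ethylene ketal).
2. Enabling feature: in ring A the C3 oxygen lies between C2 and C4, so C2–C3–C4 (with C19) is an acetoacetate 1,3-bis-nucleophile. C1 and C5 both sit on quaternary C10, so ring B with a C1 aldehyde next to its C5 ketone is a 1,3-bis-electrophile. A formal [3+3] cyclocondensation therefore closes ring A onto ring B and forges the hindered C4–C5 bond.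
3. Forward order: ring B is bought; C9 vinyl, C10 methyl and C10 CH2OH/CHO are added; ring A is annulated (step 6); then C4 methyl with trans ring fusion, C8 methylene, C3/C19 oxygens; the butenolide ring is bought and attached last.
4. Stereochemistry: C9 from a catalyst-controlled desymmetrising vinyl addition (Rh/(R)-BINAP); C10 by alkylation anti to the C9 vinyl; C5 and C4 by Li/NH3 reductive methylation; C3 by axial hydride delivery; (E)-C11=C12 from the Heck mechanism.

Key step: step 6

Remarks on the chemistry:
- Atoms carry labdane numbers throughout. In the monocyclic compounds the ketal carbon is C8, the vinyl-bearing carbon C9, the methyl-bearing carbon C10 and the ketone carbon C5. α is the face of the C10 methyl group.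
- Assumption: the facial sense of the Rh/(R)-BINAP addition follows the established model for cyclohex-2-enone; if the opposite sense were found, (S)-BINAP would be used.
- Assumption: compounds 1, 2, 10 and 21 are taken as commercially available.

Step 1
Reactants: 1 1,4-dioxaspiro[4.5]deca-6,9-dien-8-one; 2 potassium vinyltrifluoroborate
Product: 3 (10R)-10-ethenyl-1,4-dioxaspiro[4.5]dec-6-en-8-one
Conditions: 2 (0.9 equiv), [Rh(cod)Cl]2 (2.5 mol %), (R)-BINAP (6 mol %), Et3N (1 equiv), toluene/H2O 10:1, 30 °C
Reagents that add atoms: potassium vinyltrifluoroborate (2), [K+].C=C[B-](F)(F)F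
Why: Hayashi–Miyaura rhodium-catalysed asymmetric 1,4-addition of an alkenyltrifluoroborate, a reaction type known on quinone monoketal enones, should desymmetrise the dienone by adding vinyl to the α face of one enone and so set C9; the adduct is more hindered than 1, which limits double addition.

Step 2
Reactants: 3 (10R)-10-ethenyl-1,4-dioxaspiro[4.5]dec-6-en-8-one
Product: 5 (9S,10S)-10-ethenyl-9-methyl-1,4-dioxaspiro[4.5]dec-6-en-8-one, via lithium dienolate 4 (not isolated)
Conditions: LiN(i-Pr)2 (1.05 equiv), THF, −78 °C; MeI (3 equiv), −78 → −30 °C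
Reagents that add atoms: iodomethane, CI
Why: Kinetic deprotonation can occur only at C10 (C8 is a ketal carbon and the other α-carbon is vinylic), and SN2 methylation of the cross-conjugated enolate should place the future C20 methyl anti to the vinyl group; this centre is made planar again in step 3, so its configuration is immaterial.

Step 3
Reactants: 5 (9S,10S)-10-ethenyl-9-methyl-1,4-dioxaspiro[4.5]dec-6-en-8-one
Product: 7 (9R,10S)-10-ethenyl-9-(hydroxymethyl)-9-methyl-1,4-dioxaspiro[4.5]dec-6-en-8-one, via lithium dienolate 6 (not isolated)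
Conditions: LiN(i-Pr)2 (1.1 equiv), THF, −78 → −40 °C; monomeric CH2O (gas), −78 °C; H2O quench at −78 °C
Reagents that add atoms: formaldehyde, C=O
Why: Regiospecific re-enolisation at the same carbon and aldol addition to formaldehyde (enolate hydroxymethylation) should create quaternary C10, the CH2OH (future C1) entering anti to the pseudoaxial C9 vinyl group so that methyl is cis and C1 trans to vinyl; the cold quench prevents retro-aldol loss of formaldehyde.

Step 4
Reactants: 7 (9R,10S)-10-ethenyl-9-(hydroxymethyl)-9-methyl-1,4-dioxaspiro[4.5]dec-6-en-8-one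
Product: 8 (6S,7R)-6-ethenyl-7-(hydroxymethyl)-7-methyl-1,4-dioxaspiro[4.5]decan-8-one
Conditions: [(Ph3P)CuH]6 (0.4 equiv), H2O (3 equiv), benzene, rt
Reagents that add atoms: none
Why: Conjugate reduction with the phosphine copper hydride (hydride to C7, protonation of the copper enolate) should saturate the ring B enone, which has served as a blocking group, while leaving the isolated vinyl group, the ketal and the free alcohol untouched; no stereocentre is affected.

Step 5
Reactants: 8 (6S,7R)-6-ethenyl-7-(hydroxymethyl)-7-methyl-1,4-dioxaspiro[4.5]decan-8-one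
Product: 9 (6S,7R)-6-ethenyl-7-methyl-8-oxo-1,4-dioxaspiro[4.5]decane-7-carbaldehyde
Conditions: Dess–Martin periodinane, CH2Cl2, 0 °C → rt
Reagents that add atoms: none
Why: Dess–Martin oxidation of the neopentyl primary alcohol under neutral conditions should give the β-keto aldehyde, which cannot enolise or epimerise at quaternary C10 and is not exposed to nucleophilic base that could deformylate it.

Step 6
Reactants: 9 (6S,7R)-6-ethenyl-7-methyl-8-oxo-1,4-dioxaspiro[4.5]decane-7-carbaldehyde; 10 1-methoxy-1,3-bis(trimethylsilyloxy)buta-1,3-diene (Chan's diene)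
Product: 13 methyl 8,8-(ethylenedioxy)-3-oxo-13,14,15,16,17,18-hexanor-ent-labda-1,4,11-trien-19-oate, via bis-silyl aldol adduct 11 (not isolated), via ring-closed bis-silyl ether 12 (not isolated)
Conditions: TiCl4 (1.1 equiv, precomplexed with 9), CH2Cl2, −78 °C; 10 (1.2 equiv), −78 → −20 °C; then Et3N (5 equiv), 0 °C → rt
Reagents that add atoms: 1-methoxy-1,3-bis(trimethylsilyloxy)buta-1,3-diene (10), COC(O[Si](C)(C)C)=CC(=C)O[Si](C)(C)C
Why: TiCl4 chelates the C1 aldehyde and C5 ketone of 9; the terminal carbon of the diene adds to the aldehyde (vinylogous Mukaiyama aldol, C1–C2), the remaining β-keto ester silyl enol ether then adds to the titanium-activated C5 ketone (intramolecular Mukaiyama aldol, C4–C5), and amine-assisted β-elimination of the C5 and C1 oxygens gives the cross-conjugated dienone. The closest known reaction type is the Chan–Brownbridge formal [3+3] cyclocondensation of 1,3-bis(silyl enol ethers) with 1,3-dicarbonyl dielectrophiles, including cases where a quaternary central carbon stops the sequence at the cyclohexenone stage. Ring A closes by a 6-(enolexo)-exo-trig aldol addition onto the ring B ketone, and because this closure precedes loss of the C1 oxygen the C1=C2 double bond forms inside the ring. No new stereocentre is created: C9 and C10 cannot enolise and are carried through, while C4 and C5 are left trigonal on purpose so that step 8 sets them. The step needs regioselectivity (diene terminus to C1, central carbon to C5), secured by the higher electrophilicity of the aldehyde over the hindered ketone and the higher nucleophilicity of the diene terminus. It also needs chemoselectivity over the C8 dioxolane, secured by binding the single equivalent of TiCl4 in the β-keto aldehyde chelate at low temperature and buffering with Et3N before warming.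

Step 7
Reactants: 13 methyl 8,8-(ethylenedioxy)-3-oxo-13,14,15,16,17,18-hexanor-ent-labda-1,4,11-trien-19-oate
Product: 14 methyl 8,8-(ethylenedioxy)-3-oxo-13,14,15,16,17,18-hexanor-ent-labda-4,11-dien-19-oate
Conditions: [(Ph3P)CuH]6 (0.4 equiv), H2O (3 equiv), benzene, rt
Reagents that add atoms: none
Why: Conjugate reduction with the bulky copper hydride should deliver hydride only to C1 of the disubstituted enone, since the doubly activated C4=C5 bond is tetrasubstituted and flanked by quaternary C10; protonation gives the conjugated enone ester.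

Step 8
Reactants: 14 methyl 8,8-(ethylenedioxy)-3-oxo-13,14,15,16,17,18-hexanor-ent-labda-4,11-dien-19-oate
Product: 16 methyl 8,8-(ethylenedioxy)-3-oxo-13,14,15,16,17-pentanor-ent-labd-11-en-19-oate, via lithium enolate 15 (not isolated)
Conditions: Li (2.2 equiv), liquid NH3/THF, t-BuOH (1.0 equiv), −78 → −33 °C; NH3 evaporated; MeI (5 equiv), THF, −78 → 0 °C
Reagents that add atoms: iodomethane, CI
Why: Stork reductive alkylation: two-electron reduction of the alkylidene β-keto ester and axial protonation at C5 anti to the C10 methyl should give the trans-decalin lithium enolate, which is C-methylated from the β face opposite the axial C10 methyl, so the new methyl is equatorial and the ester (C19) axial; the isolated vinyl group and the ketal are inert to Li/NH3.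

Step 9
Reactants: 16 methyl 8,8-(ethylenedioxy)-3-oxo-13,14,15,16,17-pentanor-ent-labd-11-en-19-oate
Product: 17 methyl 3,8-dioxo-13,14,15,16,17-pentanor-ent-labd-11-en-19-oate
Conditions: 1 M aq. HCl, THF, 0 °C → rt
Reagents that add atoms: water, O
Why: Acid-catalysed ketal hydrolysis should free the C8 ketone; migration of the β,γ-double bond into conjugation is disfavoured because an ethylidene group at C9 would suffer A(1,3) strain with quaternary C10 and mild conditions keep enolisation toward C9 slow, and the C9 side chain already sits in the stable equatorial position.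

Step 10
Reactants: 17 methyl 3,8-dioxo-13,14,15,16,17-pentanor-ent-labd-11-en-19-oate
Product: 18 methyl 3-oxo-13,14,15,16-tetranor-ent-labda-8(17),11-dien-19-oate
Conditions: Ph3PCH3Br (1.5 equiv), KN(SiMe3)2 (1.4 equiv), THF, 0 °C; then 17, 0 °C → rt
Reagents that add atoms: methyltriphenylphosphonium bromide, C[P+](c1ccccc1)(c1ccccc1)c1ccccc1.[Br-]
Why: Wittig methylenation should occur only at the C8 ketone, because the C3 ketone is neopentylic (next to quaternary C4) and the ester does not react with the non-stabilised ylide at this temperature; C9 keeps its equatorial side chain.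

Step 11
Reactants: 18 methyl 3-oxo-13,14,15,16-tetranor-ent-labda-8(17),11-dien-19-oate
Product: 19 13,14,15,16-tetranor-ent-labda-8(17),11-diene-3α,19-diol
Conditions: LiAlH4 (3 equiv), THF, 0 °C → rt; aqueous work-up
Reagents that add atoms: none
Why: LiAlH4 should reduce the ester to the C19 primary alcohol and the C3 ketone by axial hydride delivery from the unhindered β face, as in 4,4-disubstituted 3-keto terpenoids, giving the equatorial 3α-alcohol; both alkenes are inert.

Step 12
Reactants: 19 13,14,15,16-tetranor-ent-labda-8(17),11-diene-3α,19-diol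
Product: 20 3α-hydroxy-13,14,15,16-tetranor-ent-labda-8(17),11-dien-19-yl acetate
Conditions: AcCl (1.1 equiv), 2,4,6-collidine (2 equiv), CH2Cl2, −78 °C
Reagents that add atoms: acetyl chloride, CC(Cl)=O
Why: Low-temperature acylation with acetyl chloride and a hindered pyridine base should acetylate the primary C19 alcohol selectively over the secondary C3 alcohol, which is flanked by quaternary C4.

Step 13
Reactants: 20 3α-hydroxy-13,14,15,16-tetranor-ent-labda-8(17),11-dien-19-yl acetate; 21 3-bromofuran-2(5H)-one
Product: 22 19-O-acetyl-14-deoxy-11,12-didehydroandrographolide (target CNP0346413.1)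
Conditions: Pd(OAc)2 (10 mol %), Bu4NCl (1 equiv), NaHCO3 (2.5 equiv), DMF, 60 °C
Reagents that add atoms: 3-bromofuran-2(5H)-one (21), O=C1OCC=C1Br
Why: Mizoroki–Heck reaction: oxidative addition of zerovalent palladium into the C–Br bond, insertion of the monosubstituted C11=C12 alkene with C–C bond formation at terminal C12 (the 1,1-disubstituted C8 methylene reacts much more slowly) and syn β-hydride elimination of a C12 hydrogen should give the lactone-conjugated (E)-diene; the inorganic base avoids amine addition to the bromobutenolide.

**Compound list**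
1 | 1,4-dioxaspiro[4.5]deca-6,9-dien-8-one (p-benzoquinone mono(ethylene ketal)) | O=C1C=CC2(OCCO2)C=C1 | starting material
2 | potassium vinyltrifluoroborate | [K+].C=C[B-](F)(F)F | starting material
3 | (10R)-10-ethenyl-1,4-dioxaspiro[4.5]dec-6-en-8-one | O=C1C=CC2(OCCO2)[C@@H](C=C)C1 | intermediate
4 | lithium dienolate of 3 | [Li+].[O-]C1=C[C@H](C=C)C2(OCCO2)C=C1 | intermediate (not isolated)
5 | (9S,10S)-10-ethenyl-9-methyl-1,4-dioxaspiro[4.5]dec-6-en-8-one (methyl trans to vinyl) | O=C1C=CC2(OCCO2)[C@@H](C=C)[C@@H]1C | intermediate
6 | lithium dienolate of 5 | [Li+].[O-]C1=C(C)[C@H](C=C)C2(OCCO2)C=C1 | intermediate (not isolated)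
7 | (9R,10S)-10-ethenyl-9-(hydroxymethyl)-9-methyl-1,4-dioxaspiro[4.5]dec-6-en-8-one (CH2OH trans, methyl cis to vinyl) | O=C1C=CC2(OCCO2)[C@@H](C=C)[C@]1(C)CO | intermediate
8 | (6S,7R)-6-ethenyl-7-(hydroxymethyl)-7-methyl-1,4-dioxaspiro[4.5]decan-8-one | O=C1CCC2(OCCO2)[C@@H](C=C)[C@]1(C)CO | intermediate
9 | (6S,7R)-6-ethenyl-7-methyl-8-oxo-1,4-dioxaspiro[4.5]decane-7-carbaldehyde | O=C1CCC2(OCCO2)[C@@H](C=C)[C@]1(C)C=O | intermediate
10 | 1-methoxy-1,3-bis(trimethylsilyloxy)buta-1,3-diene (Chan's diene) | COC(O[Si](C)(C)C)=CC(=C)O[Si](C)(C)C | starting material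
11 | bis-silyl aldol adduct: methyl 3,5-bis(trimethylsilyloxy)-5-[(6S,7R)-6-ethenyl-7-methyl-8-oxo-1,4-dioxaspiro[4.5]decan-7-yl]pent-2-enoate (C1 carbinol epimers) | COC(=O)C=C(O[Si](C)(C)C)CC(O[Si](C)(C)C)[C@]1(C)C(=O)CCC2(OCCO2)[C@H]1C=C | intermediate (not isolated)
12 | ring-closed bis-silyl ether: ring A closed, C1 and C5 as trimethylsilyl ethers, C3 ketone, C4 ester (new centres unassigned) | COC(=O)C1C(=O)CC(O[Si](C)(C)C)[C@@]2(C)[C@H](C=C)C3(OCCO3)CCC12O[Si](C)(C)C | intermediate (not isolated)
13 | methyl 8,8-(ethylenedioxy)-3-oxo-13,14,15,16,17,18-hexanor-ent-labda-1,4,11-trien-19-oate (9α-vinyl, 10α-methyl) | COC(=O)C1=C2CCC3(OCCO3)[C@@H](C=C)[C@]2(C)C=CC1=O | intermediate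
14 | methyl 8,8-(ethylenedioxy)-3-oxo-13,14,15,16,17,18-hexanor-ent-labda-4,11-dien-19-oate | COC(=O)C1=C2CCC3(OCCO3)[C@@H](C=C)[C@]2(C)CCC1=O | intermediate
15 | lithium enolate of the trans-fused β-keto ester (5β-H) | O1CCOC12CC[C@@H]3C(C(=O)OC)=C([O-])CC[C@@]3(C)[C@@H]2C=C.[Li+] | intermediate (not isolated)
16 | methyl 8,8-(ethylenedioxy)-3-oxo-13,14,15,16,17-pentanor-ent-labd-11-en-19-oate (5β-H, 4β-methyl, 4α-CO2Me) | O1CCOC12CC[C@@H]3[C@](C)(C(=O)OC)C(=O)CC[C@@]3(C)[C@@H]2C=C | intermediate
17 | methyl 3,8-dioxo-13,14,15,16,17-pentanor-ent-labd-11-en-19-oate | O=C1CC[C@@H]2[C@](C)(C(=O)OC)C(=O)CC[C@@]2(C)[C@@H]1C=C | intermediate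
18 | methyl 3-oxo-13,14,15,16-tetranor-ent-labda-8(17),11-dien-19-oate | C=C1CC[C@@H]2[C@](C)(C(=O)OC)C(=O)CC[C@@]2(C)[C@@H]1C=C | intermediate
19 | 13,14,15,16-tetranor-ent-labda-8(17),11-diene-3α,19-diol (3-OH equatorial) | C=C1CC[C@@H]2[C@](C)(CO)[C@H](O)CC[C@@]2(C)[C@@H]1C=C | intermediate
20 | 3α-hydroxy-13,14,15,16-tetranor-ent-labda-8(17),11-dien-19-yl acetate | C=C1CC[C@@H]2[C@](C)(COC(C)=O)[C@H](O)CC[C@@]2(C)[C@@H]1C=C | intermediate
21 | 3-bromofuran-2(5H)-one | O=C1OCC=C1Br | starting material
22 | 19-O-acetyl-14-deoxy-11,12-didehydroandrographolide | C=C1CC[C@@H]2[C@](C)(COC(C)=O)[C@H](O)CC[C@@]2(C)[C@@H]1/C=C/C1=CCOC1=O | target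

**Step count and risks**
Total steps: 13. Longest linear sequence: 13 steps (from 1; compounds 2, 10 and 21 enter as bought fragments).

Steps most likely to fail:

1. Step 6 (key step). What may go wrong: Lewis-acid opening of the C8 dioxolane in competition with the aldehyde, slow closure onto the hindered C5 ketone, or incomplete β-elimination. The fallback avoids Lewis acid and uses a symmetrical bis-nucleophile. It sets out from 9: condensation with dimethyl 3-oxopentanedioate under piperidinium acetate catalysis in toluene with azeotropic removal of water (double Knoevenagel [3+3], both ring A bonds still formed in one operation) should give dienone diester F1. Reduction of its trisubstituted C1=C2 bond with [(Ph3P)CuH]6 gives β-keto diester F2. Krapcho dealkoxycarbonylation (LiCl, wet DMSO, 130 °C) should remove only the enolisable C2 ester, because the C4 carboxyl sits on the C4=C5 double bond and cannot decarboxylate by the β-keto acid pathway. The fallback comes back to the route at 14.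

2. Step 10. What may go wrong: enolisation of the C8 ketone toward C9 by the basic ylide, with migration of the C11=C12 double bond into conjugation, or competing attack at the C3 ketone. The fallback is a non-basic addition–elimination. It sets out from 17: Me3SiCH2MgCl with CeCl3 in THF at −78 °C should add to the unhindered C8 ketone to give β-hydroxysilane F3, and Peterson elimination (aqueous HF, MeCN, 0 °C) then comes back to the route at 18.

3. Step 13. What may go wrong: slow insertion of the hindered alkene, palladium hydride migration of the exocyclic C8 double bond, or base-induced decomposition of the bromobutenolide. The fallback is a two-stage cross-coupling. It sets out from 20: cross-metathesis with vinylboronic acid pinacol ester (second-generation Grubbs catalyst, (H2IMes)(PCy3)Cl2Ru=CHPh, CH2Cl2, 40 °C) should give (E)-alkenylboronate F4, and Suzuki–Miyaura coupling with 21 (Pd(dppf)Cl2, K3PO4, THF/H2O, 50 °C) comes back to the route at 22.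

**Further compounds**
F1 | step 6 | dimethyl 8,8-(ethylenedioxy)-3-oxo-hexanor-ent-labda-1,4,11-triene-2,19-dicarboxylate (dienone diester) | COC(=O)C1=C2CCC3(OCCO3)[C@@H](C=C)[C@]2(C)C=C(C(=O)OC)C1=O
F2 | step 6 | dimethyl 8,8-(ethylenedioxy)-3-oxo-hexanor-ent-labda-4,11-diene-2,19-dicarboxylate (β-keto diester, C2 epimers) | COC(=O)C1=C2CCC3(OCCO3)[C@@H](C=C)[C@]2(C)CC(C(=O)OC)C1=O
F3 | step 10 | methyl 8-hydroxy-3-oxo-8-[(trimethylsilyl)methyl]-13,14,15,16,17-pentanor-ent-labd-11-en-19-oate (β-hydroxysilane, C8 epimers) | C[Si](C)(C)CC1(O)CC[C@@H]2[C@](C)(C(=O)OC)C(=O)CC[C@@]2(C)[C@@H]1C=C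
F4 | step 13 | (E)-alkenylboronate: pinacol boronate at C12 of 20 | C=C1CC[C@@H]2[C@](C)(COC(C)=O)[C@H](O)CC[C@@]2(C)[C@@H]1/C=C/B1OC(C)(C)C(C)(C)O1
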